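**Plan**
1. Cuts: the acetate C–O bond last; then two ring bonds at once, CH2–CH= and CH(chain)–CMe2. This divides the cyclohexene into a C5 epoxide (ring CH2, CH–O and CMe2) and the CH2–C(CH3)=CH end of an all-E C25 chain. The chain is cut at its central tail-to-tail CH2–CH2 bond into a C10 piece and farnesyl bromide.
2. Enabling feature: in the ring the oxygen-bearing CH lies between CH2 and the quaternary CMe2, which is an opened 2,2-dimethyloxirane, and the ring alkene CH=C(CH3) is flanked by the chain-bearing CH. A PhSO2 group on the future =CH carbon makes it a carbanion for the first bond and then leaves as a radical from the ring, so the alkene can only form between CH and C(CH3).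
3. Forward: geranyl sulfone, ω-hydroxylation, coupling with farnesyl bromide, desulfonylation, terminal allyl sulfone (C25). A one-flask alkylation with the epoxy iodide followed by trivalent-titanium radical 6-endo cyclization then closes the only ring, and acetylation finishes the route.
4. Stereochemistry: the C–O centre comes from Sharpless asymmetric epoxidation of prenol. The chain-bearing centre follows from it in the chair-like ring closure (1,3-cis). The E alkenes come from E-geranyl bromide, E,E-farnesyl bromide and E-selective SeO2 oxidation.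

Key step: step 8

Remark: geranyl bromide and farnesyl bromide are taken as the commercial all-E compounds; in step 8 the carbanion alkylation and the radical ring closure follow each other in the same flask without work-up.

Step 1
Reactants: 1 (2E)-1-bromo-3,7-dimethylocta-2,6-diene (geranyl bromide)
Product: 2 [(2E)-3,7-dimethylocta-2,6-dien-1-yl]sulfonylbenzene (geranyl phenyl sulfone)
Conditions: PhSO2Na, DMF, rt
Reagents that add atoms: sodium benzenesulfinate, [Na+].[O-]S(=O)c1ccccc1
Why: SN2 substitution of the primary allylic bromide by the sulfur of the sulfinate should give the allyl sulfone without touching the 2E alkene.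

Step 2
Reactants: 2 geranyl phenyl sulfone
Product: 3 (2E,6E)-2,6-dimethyl-8-(phenylsulfonyl)octa-2,6-dien-1-ol
Conditions: SeO2 (0.3 equiv), t-BuOOH, salicylic acid (cat.), CH2Cl2, rt
Reagents that add atoms: tert-butyl hydroperoxide, CC(C)(C)OO
Why: Catalytic SeO2 allylic oxidation (ene reaction, then [2,3]-sigmatropic shift) should hydroxylate the E-methyl group of the electron-rich terminal alkene and spare the alkene next to the sulfone, the E geometry following from the mechanism.

Step 3
Reactants: 3 (2E,6E)-2,6-dimethyl-8-(phenylsulfonyl)octa-2,6-dien-1-ol; 4 (2E,6E)-1-bromo-3,7,11-trimethyldodeca-2,6,10-triene (farnesyl bromide)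
Product: 5 (2E,6E,10E,14E)-2,6,11,15,19-pentamethyl-8-(phenylsulfonyl)icosa-2,6,10,14,18-pentaen-1-ol
Conditions: n-BuLi (2.1 equiv), THF, −78 °C; then 4, −78 to −20 °C
Reagents that add atoms: none
Why: Sulfone-carbanion allylic alkylation: the alkoxide/α-sulfonyl dianion should react at carbon (SN2) with the primary allylic bromide and join the two chain pieces tail to tail, the new sulfonyl-bearing centre being removed in step 4.

Step 4
Reactants: 5 C25 hydroxy sulfone
Product: 6 (2E,6E,10E,14E)-2,6,11,15,19-pentamethylicosa-2,6,10,14,18-pentaen-1-ol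
Conditions: PdCl2(dppp) (5 mol %), LiBHEt3, THF, 0 °C
Reagents that add atoms: none
Why: Palladium-catalysed reductive desulfonylation: zerovalent palladium ionises the allylic sulfone and hydride is delivered to the less substituted allyl terminus, which should leave the trisubstituted E alkene in place.

Step 5
Reactants: 6 C25 allylic alcohol
Product: 8 [(2E,6E,10E,14E)-2,6,11,15,19-pentamethylicosa-2,6,10,14,18-pentaen-1-yl]sulfonylbenzene, via C25 allylic bromide 7 (not isolated)
Conditions: PBr3, pyridine (cat.), Et2O, −10 °C; then PhSO2Na, DMF, rt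
Reagents that add atoms: sodium benzenesulfinate, [Na+].[O-]S(=O)c1ccccc1
Why: Bromination of the primary allylic alcohol and SN2 substitution by sulfinate sulfur should give the terminal allyl sulfone with the 2E alkene retained.

Step 6
Reactants: 9 3-methylbut-2-en-1-ol (prenol)
Product: 11 [(2S)-3,3-dimethyloxiran-2-yl]methyl 4-methylbenzenesulfonate, via epoxy alcohol 10 (not isolated)
Conditions: Ti(OiPr)4 (5 mol %), L-(+)-diethyl tartrate (7 mol %), t-BuOOH, 4 Å MS, CH2Cl2, −20 °C; then P(OMe)3; then TsCl, Et3N, DMAP (cat.), −10 °C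
Reagents that add atoms: tert-butyl hydroperoxide, CC(C)(C)OO; 4-methylbenzenesulfonyl chloride, Cc1ccc(cc1)S(Cl)(=O)=O
Why: Sharpless asymmetric epoxidation: the titanium–L-tartrate catalyst delivers oxygen to one face of the allylic alcohol and should set the S epoxide centre, and tosylation in the same flask avoids isolating the water-soluble epoxy alcohol.

Step 7
Reactants: 11 (S)-epoxy tosylate
Product: 12 (2R)-2-(iodomethyl)-3,3-dimethyloxirane
Conditions: NaI, NaHCO3, acetone, rt, dark
Reagents that add atoms: sodium iodide, [Na+].[I-]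
Why: Finkelstein exchange (SN2 at the primary carbon) should give the iodide without touching the epoxide centre, whose descriptor changes to R only through the priority rules.

Step 8
Reactants: 8 C25 allyl sulfone; 12 (2R)-2-(iodomethyl)-3,3-dimethyloxirane
Product: 14 (1S,5R)-4,6,6-trimethyl-5-[(3E,7E,11E)-3,8,12,16-tetramethylheptadeca-3,7,11,15-tetraen-1-yl]cyclohex-3-en-1-ol (camelliol C), via epoxy sulfone 13 (not isolated)
Conditions: n-BuLi (1.0 equiv), THF, −78 °C; 12, −78 to −40 °C; then transfer into Cp2TiCl2 (20 mol %), Mn dust, 2,4,6-collidine·HCl, THF, rt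
Reagents that add atoms: none
Why: Proposed new method: the lithio derivative of 8 is alkylated at its sulfonyl-bearing carbon by the primary iodide of 12 (SN2), which makes the CH2–CH bond and gives 13; Cp2TiCl (trivalent titanium, from Cp2TiCl2 and Mn) then opens the 2,2-dimethyloxirane homolytically to the tertiary β-titanoxy radical, which adds to the CH end of the neighbouring trisubstituted alkene, makes the CMe2–CH bond and the ring, and the tertiary ring radical expels PhSO2•, so that the alkene can only lie between the ring CH and C(CH3). The closest known reaction types are the Cp2TiCl-mediated radical cyclization of epoxypolyprenes, which normally ends by hydrogen loss to an exocyclic alkene, and radical allylation with allyl sulfones (addition followed by β-scission of the C–S bond); both halves are known and their union on one substrate is the new element. The six-membered ring closes in the 6-endo-trig mode because the inner alkene carbon carries the methyl group and attack at the CH end gives a tertiary radical. The chain-bearing stereocentre is controlled by the carbinol centre from step 6 through a chair-like transition state in which the O–Ti group and the chain on the E alkene are both equatorial, which should give the 1,3-cis (1S,5R) ring; the sulfonyl-bearing centre of 13 is destroyed. The step needs α- and not γ-alkylation of the allyl anion (the sulfonyl group localises the charge), loss of PhSO2• faster than a second cyclization onto the next chain alkene (the weak C–S bond β to the radical), and fast reduction of PhSO2• by the excess reductant so that it does not add reversibly to the chain alkenes.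

Step 9
Reactants: 14 camelliol C
Product: 15 (1S,5R)-4,6,6-trimethyl-5-[(3E,7E,11E)-3,8,12,16-tetramethylheptadeca-3,7,11,15-tetraen-1-yl]cyclohex-3-en-1-yl acetate
Conditions: Ac2O, pyridine, DMAP (cat.), CH2Cl2, rt
Reagents that add atoms: acetic anhydride, CC(=O)OC(C)=O
Why: DMAP-catalysed O-acylation of the secondary alcohol should give the acetate with retention at the carbinol centre, since the C–O bond is not broken.

**Compound list**
1 | (2E)-1-bromo-3,7-dimethylocta-2,6-diene (geranyl bromide) | CC(C)=CCC/C(C)=C/CBr | starting material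
2 | [(2E)-3,7-dimethylocta-2,6-dien-1-yl]sulfonylbenzene | CC(C)=CCC/C(C)=C/CS(=O)(=O)c1ccccc1 | intermediate
3 | (2E,6E)-2,6-dimethyl-8-(phenylsulfonyl)octa-2,6-dien-1-ol | OC/C(C)=C/CC/C(C)=C/CS(=O)(=O)c1ccccc1 | intermediate
4 | (2E,6E)-1-bromo-3,7,11-trimethyldodeca-2,6,10-triene (farnesyl bromide) | CC(C)=CCC/C(C)=C/CC/C(C)=C/CBr | starting material
5 | (2E,6E,10E,14E)-2,6,11,15,19-pentamethyl-8-(phenylsulfonyl)icosa-2,6,10,14,18-pentaen-1-ol (racemic at C8) | OC/C(C)=C/CC/C(C)=C/C(C/C=C(\C)CC/C=C(\C)CCC=C(C)C)S(=O)(=O)c1ccccc1 | intermediate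
6 | (2E,6E,10E,14E)-2,6,11,15,19-pentamethylicosa-2,6,10,14,18-pentaen-1-ol | OC/C(C)=C/CC/C(C)=C/CC/C=C(\C)CC/C=C(\C)CCC=C(C)C | intermediate
7 | (2E,6E,10E,14E)-1-bromo-2,6,11,15,19-pentamethylicosa-2,6,10,14,18-pentaene | BrC/C(C)=C/CC/C(C)=C/CC/C=C(\C)CC/C=C(\C)CCC=C(C)C | intermediate
8 | [(2E,6E,10E,14E)-2,6,11,15,19-pentamethylicosa-2,6,10,14,18-pentaen-1-yl]sulfonylbenzene | O=S(=O)(C/C(C)=C/CC/C(C)=C/CC/C=C(\C)CC/C=C(\C)CCC=C(C)C)c1ccccc1 | intermediate
9 | 3-methylbut-2-en-1-ol (prenol) | CC(C)=CCO | starting material
10 | [(2S)-3,3-dimethyloxiran-2-yl]methanol | OC[C@@H]1OC1(C)C | intermediate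
11 | [(2S)-3,3-dimethyloxiran-2-yl]methyl 4-methylbenzenesulfonate | Cc1ccc(cc1)S(=O)(=O)OC[C@@H]1OC1(C)C | intermediate
12 | (2R)-2-(iodomethyl)-3,3-dimethyloxirane | IC[C@@H]1OC1(C)C | intermediate
13 | (2S)-3,3-dimethyl-2-[(3E,7E,11E,15E)-3,7,12,16,20-pentamethyl-2-(phenylsulfonyl)henicosa-3,7,11,15,19-pentaen-1-yl]oxirane (both epimers at the sulfonyl-bearing carbon) | CC1(C)O[C@H]1CC(S(=O)(=O)c2ccccc2)/C(C)=C/CC/C(C)=C/CC/C=C(\C)CC/C=C(\C)CCC=C(C)C | intermediate
14 | (1S,5R)-4,6,6-trimethyl-5-[(3E,7E,11E)-3,8,12,16-tetramethylheptadeca-3,7,11,15-tetraen-1-yl]cyclohex-3-en-1-ol (camelliol C) | O[C@H]1CC=C(C)[C@@H](CC/C(C)=C/CC/C=C(\C)CC/C=C(\C)CCC=C(C)C)C1(C)C | intermediate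
15 | (1S,5R)-4,6,6-trimethyl-5-[(3E,7E,11E)-3,8,12,16-tetramethylheptadeca-3,7,11,15-tetraen-1-yl]cyclohex-3-en-1-yl acetate | CC(=O)O[C@H]1CC=C(C)[C@@H](CC/C(C)=C/CC/C=C(\C)CC/C=C(\C)CCC=C(C)C)C1(C)C | target

Total step count: 9. Longest linear sequence: 7 steps (1, 2, 3, 4, 5, 8, 9).

**Steps most likely to fail**

Step 8 (carries the proposed new method). The carbanion may attack iodine and open the epoxide by elimination instead of substituting at carbon. The tertiary radical may be reduced before it cyclises, or may close 5-exo. PhSO2• may add and leave along the chain and erode the E geometry. Facial control at the chain-bearing centre may be incomplete. The fallback uses known chemistry and moves the ring closure to an enzyme. It sets out from alcohol 6, whose bromide 7 is isolated this time. Alkylation of LiCH2CN with 7 gives (4E,8E,12E,16E)-4,8,13,17,21-pentamethyldocosa-4,8,12,16,20-pentaenenitrile F1. Reduction with i-Bu2AlH at −78 °C and hydrolysis gives (4E,8E,12E,16E)-4,8,13,17,21-pentamethyldocosa-4,8,12,16,20-pentaenal F2. Diphenylsulfonium isopropylide converts the aldehyde into racemic 2,2-dimethyl-3-[(3E,7E,11E,15E)-3,7,12,16,20-pentamethylhenicosa-3,7,11,15,19-pentaen-1-yl]oxirane F3 (2,3-oxidosqualene). An oxidosqualene cyclase (recombinant camelliol C synthase, a triterpene synthase) should accept only the 3S epoxide and fold it to 14, where the route is rejoined before the acetylation.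

Step 3. The dianion may be alkylated at oxygen, farnesyl bromide may react in the SN2′ sense, or proton transfer may stall the coupling. The fallback avoids the dianion. It sets out from 3, which is silylated (TBSCl, imidazole) to tert-butyl(dimethyl){[(2E,6E)-2,6-dimethyl-8-(phenylsulfonyl)octa-2,6-dien-1-yl]oxy}silane F4. Its monoanion (n-BuLi, one equivalent) is alkylated with 4 to tert-butyl(dimethyl){[(2E,6E,10E,14E)-2,6,11,15,19-pentamethyl-8-(phenylsulfonyl)icosa-2,6,10,14,18-pentaen-1-yl]oxy}silane F5. Removal of the silyl group with Bu4NF returns to 5.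

Step 7. Iodide may open the trisubstituted epoxide, and the small volatile iodide may be lost on concentration. The fallback uses no halide. It sets out from 10, which is isolated after the epoxidation and treated with Tf2O and 2,6-lutidine at −78 °C to give [(2S)-3,3-dimethyloxiran-2-yl]methyl trifluoromethanesulfonate F6. The cold solution of this triflate serves as the electrophile for the lithio derivative of 8, and the route is rejoined at 13.

**Further compounds**
F1 | step 8 | (4E,8E,12E,16E)-4,8,13,17,21-pentamethyldocosa-4,8,12,16,20-pentaenenitrile | N#CCC/C(C)=C/CC/C(C)=C/CC/C=C(\C)CC/C=C(\C)CCC=C(C)C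
F2 | step 8 | (4E,8E,12E,16E)-4,8,13,17,21-pentamethyldocosa-4,8,12,16,20-pentaenal | O=CCC/C(C)=C/CC/C(C)=C/CC/C=C(\C)CC/C=C(\C)CCC=C(C)C
F3 | step 8 | 2,2-dimethyl-3-[(3E,7E,11E,15E)-3,7,12,16,20-pentamethylhenicosa-3,7,11,15,19-pentaen-1-yl]oxirane (racemic) | CC1(C)OC1CC/C(C)=C/CC/C(C)=C/CC/C=C(\C)CC/C=C(\C)CCC=C(C)C
F4 | step 3 | tert-butyl(dimethyl){[(2E,6E)-2,6-dimethyl-8-(phenylsulfonyl)octa-2,6-dien-1-yl]oxy}silane | CC(C)(C)[Si](C)(C)OC/C(C)=C/CC/C(C)=C/CS(=O)(=O)c1ccccc1
F5 | step 3 | tert-butyl(dimethyl){[(2E,6E,10E,14E)-2,6,11,15,19-pentamethyl-8-(phenylsulfonyl)icosa-2,6,10,14,18-pentaen-1-yl]oxy}silane | CC(C)(C)[Si](C)(C)OC/C(C)=C/CC/C(C)=C/C(C/C=C(\C)CC/C=C(\C)CCC=C(C)C)S(=O)(=O)c1ccccc1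
F6 | step 7 | [(2S)-3,3-dimethyloxiran-2-yl]methyl trifluoromethanesulfonate | O=S(=O)(OC[C@@H]1OC1(C)C)C(F)(F)F
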